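The methylene bridge is cut last: eugenin, activated at C-6, meets the only free aromatic carbon (C-5) of a (3R)-6,8-dihydroxy-3,7-dimethyl-3,4-dihydroisocoumarin. Everything rests on reading C-4/C-3 of the δ-lactone ring as a propane-1,2-diyl unit that spans aromatic C-4a and the carboxyl oxygen O-2. The key step exploits the C-1 carboxylate twice: in 2,4-dimethoxy-3-methylbenzoic acid it directs lithiation to the future C-4a, then serves as internal nucleophile. The resulting C,O-dianion reacts with (S)-propylene cyclic sulfate: aryl carbon opens the CH2 terminus, carboxylate displaces the secondary sulfate with inversion, giving lactone ring and (R)-stereocentre in one flask.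

Key step: step 2

Assumption: locants are those of the 3,4-dihydroisocoumarin (C-1, O-2, C-3 to C-8a) and of the chromone (O-1 to C-8a), and compounds 1, 4 and 9 are taken as catalogue compounds.

Step 1
Reactants: 1 (S)-propane-1,2-diol
Product: 3 (4S)-4-methyl-1,3,2-dioxathiolane 2,2-dioxide, via cyclic sulfite 2 (not isolated)
Conditions: SOCl2 (1.2 equiv), CH2Cl2, 0 °C to reflux; then RuCl3·3H2O (0.5 mol %), NaIO4 (1.5 equiv), MeCN/H2O, 0 °C
Reagents that add atoms: thionyl chloride, O=S(Cl)Cl; sodium periodate, [Na+].[O-]I(=O)(=O)=O
Why: The standard two-stage cyclic sulfate synthesis (cyclic sulfite formation, then ruthenium-catalysed periodate oxidation at sulfur) breaks no C–O bond, so the (S) centre is carried over unchanged.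

Step 2
Reactants: 4 2,4-dimethoxy-3-methylbenzoic acid; 3 (4S)-4-methyl-1,3,2-dioxathiolane 2,2-dioxide
Product: 7 (3R)-6,8-dimethoxy-3,7-dimethyl-3,4-dihydroisocoumarin, via dilithiated benzoate 5 (not isolated), via secondary sulfate salt 6 (not isolated)
Conditions: 4 added to s-BuLi/TMEDA (2.2 equiv each), THF, −78 °C, 2 h; CuBr·SMe2 (10 mol %), then 3 (1.2 equiv), −78 to 0 °C; then DMF added, 70 °C; aq. NaHCO3 work-up, extraction of the neutral lactone
Reagents that add atoms: none
Why: Proposed new method: carboxylate-directed ortho-lithiation removes H-6 of 4 to give the C,O-dianion 5, whose aryl carbon (as the catalytic arylcopper species) opens cyclic sulfate 3 by SN2 attack at the CH2 terminus to form the aryl–CH2 bond and the anionic secondary sulfate 6, and on heating in THF/DMF the neighbouring lithium carboxylate expels sulfate from the secondary carbon to form the O–CH bond. The closest known reaction types are the copper-catalysed opening of 1,2-cyclic sulfates by organometallic reagents, the double displacement of cyclic sulfates by bis-nucleophiles such as malonate, and the palladium-catalysed ortho-alkylation/lactonisation of benzoic acids with 1,2-dichloroethane; what is new is the pairing of an aryl carbanion and its ortho carboxylate on a cyclic sulfate. The δ-lactone ring closes in the 6-exo-tet mode. The C-3 stereocentre is set by the reagent: the first opening leaves the (S) carbon untouched and the second displacement is a stereospecific SN2 inversion, (S) to (R). The step needs metalation at C-6 and not C-5 (secured by the lithium carboxylate/TMEDA complex, with C-3 blocked by methyl), first attack at the primary carbon (sterics, and the graded reactivity of the cyclic sulfate, whose second leaving group is anionic and so resists β-elimination from copper) and substitution over elimination (a weakly basic, intramolecular nucleophile). Any unreacted 6 stays in the NaHCO3 phase at work-up, so that no hydrolysis with retention can erode the configuration of 7.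

Step 3
Reactants: 7 (3R)-6,8-dimethoxy-3,7-dimethyl-3,4-dihydroisocoumarin
Product: 8 (3R)-6,8-dihydroxy-3,7-dimethyl-3,4-dihydroisocoumarin
Conditions: BBr3 (4 equiv), CH2Cl2, −78 °C to rt; H2O quench
Reagents that add atoms: none
Why: In this boron tribromide aryl methyl ether cleavage, bromide attacks the two O-methyl groups (the C-8 ether is helped by chelation to the lactone carbonyl), while the secondary, non-benzylic C-3–O bond is not ionised, so C-3 stays (R).

Step 4
Reactants: 9 eugenin (5-hydroxy-7-methoxy-2-methyl-4H-chromen-4-one)
Product: 10 eugenin 5-O,6-CH2O cyclic phenylboronate (a 2-phenyl-4H-1,3,2-dioxaborin ring fused at C-5/C-6 of the chromone)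
Conditions: PhB(OH)2 (1.2 equiv), (CH2O)n (5 equiv), EtCO2H (0.3 equiv), toluene, reflux, Dean–Stark
Reagents that add atoms: phenylboronic acid, OB(O)c1ccccc1; paraformaldehyde (as formaldehyde), C=O
Why: In this boronic-acid-templated ortho-hydroxymethylation of a phenol, the aryl boronate of the 5-OH binds formaldehyde and delivers it through a six-membered transition state to the only free ortho carbon, C-6, rather than to the para carbon C-8, and the product is trapped as the stable cyclic boronate.

Step 5
Reactants: 10 eugenin 5-O,6-CH2O cyclic phenylboronate; 8 (3R)-6,8-dihydroxy-3,7-dimethyl-3,4-dihydroisocoumarin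
Product: 12 (3R)-6,8-dihydroxy-5-[(5-hydroxy-7-methoxy-2-methyl-4-oxo-4H-chromen-6-yl)methyl]-3,7-dimethyl-3,4-dihydroisocoumarin, via ortho-quinone methide 11 (not isolated)
Conditions: p-TsOH·H2O (20 mol %), 1,4-dioxane, 50 °C, 10 added slowly to 8 (1.5 equiv); aqueous work-up
Reagents that add atoms: none
Why: This is a Friedel–Crafts-type benzylation through an ortho-quinone methide, in which acid opens the dioxaborin to 11 (its protonated form is stabilised by O-5, the 7-methoxy group and O-1), and 11 is attacked by C-5 of 8, the only unsubstituted aromatic carbon there and ortho/para to both hydroxyls, with the remote C-3 centre not involved.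

Compound list
1 | (S)-propane-1,2-diol | C[C@H](O)CO | starting material
2 | (4S)-4-methyl-1,3,2-dioxathiolane 2-oxide (cyclic sulfite, mixture at sulfur) | C[C@H]1COS(=O)O1 | intermediate
3 | (4S)-4-methyl-1,3,2-dioxathiolane 2,2-dioxide | C[C@H]1COS(=O)(=O)O1 | intermediate
4 | 2,4-dimethoxy-3-methylbenzoic acid | COc1ccc(C(=O)O)c(OC)c1C | starting material
5 | lithium 6-lithio-2,4-dimethoxy-3-methylbenzoate | COc1cc([Li])c(C(=O)O[Li])c(OC)c1C | intermediate
6 | dilithium 2-[(2S)-2-(sulfonatooxy)propyl]-4,6-dimethoxy-5-methylbenzoate | COc1cc(C[C@H](C)OS(=O)(=O)O[Li])c(C(=O)O[Li])c(OC)c1C | intermediate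
7 | (3R)-6,8-dimethoxy-3,7-dimethyl-3,4-dihydroisocoumarin | COc1cc2C[C@@H](C)OC(=O)c2c(OC)c1C | intermediate
8 | (3R)-6,8-dihydroxy-3,7-dimethyl-3,4-dihydroisocoumarin | Oc1cc2C[C@@H](C)OC(=O)c2c(O)c1C | intermediate
9 | eugenin (5-hydroxy-7-methoxy-2-methyl-4H-chromen-4-one) | COc1cc2oc(C)cc(=O)c2c(O)c1 | starting material
10 | eugenin 5-O,6-CH2O cyclic phenylboronate | COc1cc2oc(C)cc(=O)c2c3OB(c4ccccc4)OCc13 | intermediate
11 | 7-methoxy-2-methyl-6-methylidene-chromene-4,5-dione (ortho-quinone methide) | COC1=CC2=C(C(=O)C1=C)C(=O)C=C(C)O2 | intermediate
12 | (3R)-6,8-dihydroxy-5-[(5-hydroxy-7-methoxy-2-methyl-4-oxo-4H-chromen-6-yl)methyl]-3,7-dimethyl-3,4-dihydroisocoumarin | COc1cc2oc(C)cc(=O)c2c(O)c1Cc1c(O)c(C)c(O)c2c1C[C@@H](C)OC2=O | target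

Total step count: 5. Longest linear sequence: 4 steps (steps 1, 2, 3 and 5).

Steps most likely to fail

Step 2 (labelled step).
- The anionic sulfate may be displaced too slowly by the carboxylate.
- Elimination toward the conjugated alkene may outrun substitution.
- The aryl anion may attack sulfur instead of carbon.
- Lithiation may be incomplete or misdirected.
- The fallback uses known chemistry, sets out from 4 and comes back at 7. Dianion 5 is generated as in the route and treated with (R)-propylene oxide (CuBr·SMe2 catalysis, THF, −78 to 0 °C). This is an established opening at the CH2 terminus that leaves the C–O bond of the stereocentre intact. Mild acidification should give 2-[(2R)-2-hydroxypropyl]-4,6-dimethoxy-5-methylbenzoic acid F1, which lactonises with retention (cat. p-TsOH, toluene, 60 °C) to 7.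

Step 5.
- The chromone electrophile may condense with itself through its own nucleophilic C-8.
- Attack may occur through oxygen instead of carbon.
- Acid may reversibly cleave and scramble the methylene bridge.
- The fallback is a blocking-group strategy that sets out from 10 and comes back at 12. NBS (1.0 equiv, MeCN, 0 °C) should brominate the only remaining aromatic C–H of 10 to give the 8-bromo cyclic phenylboronate F4. Without a nucleophilic site of its own, F4 is coupled with 8 under acid catalysis to give the 8-bromo analogue of the target F5. Hydrogenolysis of the aryl bromide (H2, Pd/C, NaOAc, EtOAc/MeOH, rt) then gives 12.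

Step 4.
- Chelation of the 5-OH to the C-4 carbonyl may hold back boronate formation so that the templated delivery stalls.
- Untemplated attack of formaldehyde at C-8 may then take over.
- The fallback is halogenation followed by cross-coupling; it sets out from 9 and comes back at 10. Benzyltrimethylammonium dichloroiodate with CaCO3 in CH2Cl2/MeOH is known to iodinate 5-hydroxy-7-alkoxy benzopyranones next to the free hydroxyl, and should give 6-iodoeugenin F2. Stille hydroxymethylation (Bu3SnCH2OH, Pd(PPh3)4, 1,4-dioxane, 100 °C) gives 6-(hydroxymethyl)eugenin F3. F3 condenses with PhB(OH)2 (toluene, azeotropic removal of water) to 10.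

Further compounds
F1 | step 2 | 2-[(2R)-2-hydroxypropyl]-4,6-dimethoxy-5-methylbenzoic acid | COc1cc(C[C@@H](C)O)c(C(=O)O)c(OC)c1C
F2 | step 4 | 6-iodoeugenin (5-hydroxy-6-iodo-7-methoxy-2-methyl-4H-chromen-4-one) | COc1cc2oc(C)cc(=O)c2c(O)c1I
F3 | step 4 | 6-(hydroxymethyl)eugenin | COc1cc2oc(C)cc(=O)c2c(O)c1CO
F4 | step 5 | 8-bromo derivative of cyclic phenylboronate 10 | COc1c(Br)c2oc(C)cc(=O)c2c3OB(c4ccccc4)OCc13
F5 | step 5 | 8-bromo (chromone C-8) analogue of the target | COc1c(Br)c2oc(C)cc(=O)c2c(O)c1Cc1c(O)c(C)c(O)c2c1C[C@@H](C)OC2=O
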